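(The data were generated by integration for an exercise; scatter was added.)

Take a closed, stirred, isothermal vessel in which a catalyst turns the charge into target and isomer of the product A. Assume that target comes from starting material and isomer of the product A from other conformer.

| flask | starting material | other conformer | protic impurity | catalyst | remark | time |
|---|---|---|---|---|---|---|
| beta | 0.10 M | 0.025 M | 0.10 M | 0.50 mM | the very flask that is asked about, followed so far |  |
| flask | 0.10 M | 0.0250 M | 0.100 M | 0.50 mM |  | 4.0 d |

beta run (percent of the starting material and other conformer together charged)

| time / h | target / % | isomer of the product A / % |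
|---|---|---|
| 6.00 | 50.3 | 17.9 |
| 12.0 | 58.3 | 18.8 |
| 15.0 | 57.9 | 17.4 |
| 25.0 | 55.0 | 19.0 |
| 30.0 | 53.4 | 18.7 |

(each reading ± 0.5 percentage points)

1. ratio of target to isomer of the product A at 80 s
2. ratio of target to isomer of the product A at 80 min
3. ratio of target to isomer of the product A at 4.0 d
4. which of target and isomer of the product A there is more of at 4.0 d

- the numbers in the tables scatter with a standard deviation of 0.5 percentage points

Draw each curve as a first-order rise with rate constant k, so that the reading at 12.0 h divided by the reading at 6.00 h equals one plus exp(−k·6.00 h). For target this gives k_T = 0.306 /h, a half-life of 2.27 h, and a level of 59.8%. For isomer of the product A it gives k_I = 0.498 /h and a level of 18.8%. That reading rests on a gap of 0.9 points against a scatter of 0.5 points, so k_I is loosely held.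

Level times k gives each starting slope, and the slopes stand in the ratio R = 1.95. Multiply R by cE/cA, the charged other conformer over the charged starting material, to get σ = 0.488, the selectivity factor: the starting ratio of target to isomer of the product A per unit of cA/cE.

The time 80 s is 0.00981 of a target half-life, so the ratio there stands near R. This reckoning has no crossing, since target starts ahead. At 80 min the curves give 2.20. After the knee target sinks to 53.4% at 30.0 h while isomer of the product A stays flat, so the ratio there reads 2.86. Commit to these figures, with target leading at 4.0 d.

The forecast gives 0.6, 1.3 and 2.1, and says “The target still leads.”

The flask gives 0.889, 1.47 and 2.77, with 51.8% of target against 18.7% of isomer of the product A at 4.0 d. The two curves level at 0.0118 d, so the early crossing does exist.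

    starting material ⇌ other conformer (K = 0.0424, k = 0.00934 /h)
    starting material + catalyst → catalyst + target (k = 407 /M/h)
    target ⇌ isomer of the product B (K = 0.560, k = 0.0422 /h)
    catalyst + other conformer → catalyst + isomer of the product A (k = 1850 /M/h)
    other conformer + protic impurity → quenched substrate (k = 0.297 /M/h)

Reread σ from the flask's ratio at 80 s: it is 0.222, lower than the 0.488 from the readings. Apply it to a neighbouring flask charged with 0.10 M of other conformer, all else held. The product σ·cA/cE gives 0.222 at 80 s, and that flask gives 0.223. At 4.0 d its ratio stands at 0.885, with 36.7% of target against 41.4% of isomer of the product A.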